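**Assumption:** the target SMILES carries no stereocentre and no assigned biaryl axis, so the target is treated as one achiral constitution; the only stereo-element on the way is the E geometry of the chalcones.

## Retrosynthetic overview

1. Target ⇐ its penta-O-benzyl ether by global hydrogenolysis; the 4'''-methoxy group is the only methyl ether carried through.
2. Ring C of the apigenin unit ⇐ iodine/DMSO oxidative cyclisation of a 2'-hydroxychalcone ⇐ Claisen–Schmidt condensation of a biaryl aldehyde with 2-hydroxy-4,6-bis(benzyloxy)acetophenone.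
3. C3'–C8'' biaryl bond ⇐ proposed gold-catalysed C8–H arylation of 5,7-di-O-benzylacacetin with 4-(benzyloxy)-3-iodobenzaldehyde (the new step).
4. 5,7-Di-O-benzylacacetin ⇐ chalcone of the same acetophenone with 4-methoxybenzaldehyde; the acetophenone ⇐ phloroacetophenone.
5. Ring order: ring C of the acacetin unit first, then the biaryl bond, then ring C of the apigenin unit; all benzene rings are bought.

## Route

**Step 1**
Reactants: 1 2,4,6-trihydroxyacetophenone (phloroacetophenone)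
Product: 2 1-[2,4-bis(benzyloxy)-6-hydroxyphenyl]ethan-1-one
Conditions: BnBr (2.05 equiv), K2CO3 (2.2 equiv), DMF, 0 °C to 25 °C
Reagents that add atoms: benzyl bromide, BrCc1ccccc1
Why: Williamson etherification (SN2) of the two free phenoxides, while the hydroxyl hydrogen-bonded to the acetyl carbonyl is far less nucleophilic and stays free.

**Step 2**
Reactants: 2 1-[2,4-bis(benzyloxy)-6-hydroxyphenyl]ethan-1-one; 3 4-methoxybenzaldehyde
Product: 4 (E)-1-[2,4-bis(benzyloxy)-6-hydroxyphenyl]-3-(4-methoxyphenyl)prop-2-en-1-one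
Conditions: KOH (50% aq., 10 equiv), EtOH, 25 °C, 24 h; then 1 M HCl work-up
Reagents that add atoms: none
Why: Claisen–Schmidt aldol condensation of the methyl ketone enolate with a non-enolisable aldehyde, and E1cB dehydration gives the conjugated enone with the thermodynamic E geometry.

**Step 3**
Reactants: 4 (E)-1-[2,4-bis(benzyloxy)-6-hydroxyphenyl]-3-(4-methoxyphenyl)prop-2-en-1-one
Product: 6 di-O-benzylacacetin (5,7-bis(benzyloxy)-2-(4-methoxyphenyl)-4H-chromen-4-one), via racemic di-O-benzylisosakuranetin 5 (not isolated)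
Conditions: I2 (10 mol %), DMSO, 130 °C, 2 h; aq. Na2S2O3 wash
Reagents that add atoms: none
Why: Iodine-catalysed oxidative cyclisation of a 2'-hydroxychalcone, in which oxa-Michael closure to the flavanone is followed by iodine-mediated dehydrogenation with DMSO reoxidising HI, so the transient flavanone stereocentre is erased.

**Step 4**
Reactants: 7 4-hydroxy-3-iodobenzaldehyde
Product: 8 4-(benzyloxy)-3-iodobenzaldehyde
Conditions: BnBr (1.1 equiv), K2CO3 (1.5 equiv), DMF, 25 °C
Reagents that add atoms: benzyl bromide, BrCc1ccccc1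
Why: Williamson etherification (SN2) of the acidic para-formyl phenoxide, to which the aryl iodide and the aldehyde are inert.

**Step 5**
Reactants: 6 di-O-benzylacacetin (1.3 equiv); 8 4-(benzyloxy)-3-iodobenzaldehyde (1.0 equiv)
Product: 9 4-(benzyloxy)-3-[5,7-bis(benzyloxy)-2-(4-methoxyphenyl)-4-oxo-4H-chromen-8-yl]benzaldehyde
Conditions: (MeDalphos)AuCl [MeDalphos = (1-Ad)2P(C6H4-2-NMe2)] (5 mol %), AgOTf (1.1 equiv), K3PO4 (1.0 equiv), 1,2-dichlorobenzene/MeOH 50:1, 80 °C, argon, dark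
Reagents that add atoms: none
Why: Proposed new method: the hemilabile P,N-ligated gold centre should add the C–I bond of 8 oxidatively (monovalent to trivalent gold), AgOTf then removes iodide to expose a strongly electrophilic aryl-gold cation that aurates 6 by electrophilic aromatic substitution at C8 (activated by O1, the 7-benzyloxy group and the para 5-benzyloxy group, and the site where 5,7-dialkoxyflavones are known to be iodinated, whereas C6 is buttressed by two benzyloxy groups and C3 is a weaker vinylogous-ester nucleophile), phosphate takes the proton, and C–C reductive elimination from the diaryl trivalent gold centre forms the C3'–C8'' bond and returns monovalent gold; the closest known reaction type is the ligand-enabled gold-catalysed C–H arylation of 1,3,5-trimethoxybenzene and indoles with aryl iodides, not yet shown on ring A of a flavone or for a biflavonoid linkage, and because 8 carries no nucleophilic arene it cannot self-couple.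

**Step 6**
Reactants: 9 4-(benzyloxy)-3-[5,7-bis(benzyloxy)-2-(4-methoxyphenyl)-4-oxo-4H-chromen-8-yl]benzaldehyde; 2 1-[2,4-bis(benzyloxy)-6-hydroxyphenyl]ethan-1-one (1.2 equiv)
Product: 10 (E)-1-[2,4-bis(benzyloxy)-6-hydroxyphenyl]-3-{4-(benzyloxy)-3-[5,7-bis(benzyloxy)-2-(4-methoxyphenyl)-4-oxo-4H-chromen-8-yl]phenyl}prop-2-en-1-one
Conditions: KOH (10 equiv), EtOH/THF 1:1, 25 °C, 36 h; then 1 M HCl work-up
Reagents that add atoms: none
Why: Claisen–Schmidt aldol condensation as in step 2, with E1cB dehydration giving the E-chalcone, while the electron-rich 5,7-dialkoxyflavone ring C resists hydroxide at room temperature.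

**Step 7**
Reactants: 10 (E)-1-[2,4-bis(benzyloxy)-6-hydroxyphenyl]-3-{4-(benzyloxy)-3-[5,7-bis(benzyloxy)-2-(4-methoxyphenyl)-4-oxo-4H-chromen-8-yl]phenyl}prop-2-en-1-one
Product: 12 penta-O-benzylpodocarpusflavone A (5,7-bis(benzyloxy)-8-{2-(benzyloxy)-5-[5,7-bis(benzyloxy)-4-oxo-4H-chromen-2-yl]phenyl}-2-(4-methoxyphenyl)-4H-chromen-4-one), via racemic 2,3-dihydro pentabenzyl ether 11 (not isolated)
Conditions: I2 (20 mol %), DMSO, 130 °C, 3 h; aq. Na2S2O3 wash
Reagents that add atoms: none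
Why: Iodine-catalysed oxidative cyclisation of the 2'-hydroxychalcone as in step 3 (oxa-Michael closure, then dehydrogenation with DMSO as terminal oxidant), and any benzyl ether lost to HI is harmless because all benzyl groups fall in step 8.

**Step 8**
Reactants: 12 penta-O-benzylpodocarpusflavone A
Product: 13 podocarpusflavone A (8-[5-(5,7-dihydroxy-4-oxo-4H-chromen-2-yl)-2-hydroxyphenyl]-5,7-dihydroxy-2-(4-methoxyphenyl)-4H-chromen-4-one)
Conditions: H2 (1 atm), 10% Pd/C, THF/MeOH 1:1, 25 °C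
Reagents that add atoms: none
Why: Heterogeneous hydrogenolysis cleaves the five benzylic C–O bonds, while the aryl methyl ether and the vinylogous-ester C2=C3 bonds of both chromones are not reduced at one atmosphere and room temperature.

## Compound list

1 | 2,4,6-trihydroxyacetophenone | CC(=O)c1c(O)cc(O)cc1O | starting material
2 | 1-[2,4-bis(benzyloxy)-6-hydroxyphenyl]ethan-1-one | CC(=O)c1c(O)cc(OCc2ccccc2)cc1OCc1ccccc1 | intermediate
3 | 4-methoxybenzaldehyde | COc1ccc(C=O)cc1 | starting material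
4 | (E)-1-[2,4-bis(benzyloxy)-6-hydroxyphenyl]-3-(4-methoxyphenyl)prop-2-en-1-one | COc1ccc(/C=C/C(=O)c2c(O)cc(OCc3ccccc3)cc2OCc2ccccc2)cc1 | intermediate
5 | racemic 5,7-bis(benzyloxy)-2-(4-methoxyphenyl)chroman-4-one (di-O-benzylisosakuranetin) | COc1ccc(C2CC(=O)c3c(OCc4ccccc4)cc(OCc4ccccc4)cc3O2)cc1 | intermediate
6 | 5,7-bis(benzyloxy)-2-(4-methoxyphenyl)-4H-chromen-4-one (di-O-benzylacacetin) | COc1ccc(-c2cc(=O)c3c(OCc4ccccc4)cc(OCc4ccccc4)cc3o2)cc1 | intermediate
7 | 4-hydroxy-3-iodobenzaldehyde | O=Cc1ccc(O)c(I)c1 | starting material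
8 | 4-(benzyloxy)-3-iodobenzaldehyde | O=Cc1ccc(OCc2ccccc2)c(I)c1 | intermediate
9 | 4-(benzyloxy)-3-[5,7-bis(benzyloxy)-2-(4-methoxyphenyl)-4-oxo-4H-chromen-8-yl]benzaldehyde | COc1ccc(-c2cc(=O)c3c(OCc4ccccc4)cc(OCc4ccccc4)c(-c4cc(C=O)ccc4OCc4ccccc4)c3o2)cc1 | intermediate
10 | (E)-1-[2,4-bis(benzyloxy)-6-hydroxyphenyl]-3-{4-(benzyloxy)-3-[5,7-bis(benzyloxy)-2-(4-methoxyphenyl)-4-oxo-4H-chromen-8-yl]phenyl}prop-2-en-1-one | COc1ccc(-c2cc(=O)c3c(OCc4ccccc4)cc(OCc4ccccc4)c(-c4cc(/C=C/C(=O)c5c(O)cc(OCc6ccccc6)cc5OCc5ccccc5)ccc4OCc4ccccc4)c3o2)cc1 | intermediate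
11 | racemic 5,7-bis(benzyloxy)-8-{2-(benzyloxy)-5-[5,7-bis(benzyloxy)-4-oxochroman-2-yl]phenyl}-2-(4-methoxyphenyl)-4H-chromen-4-one | COc1ccc(-c2cc(=O)c3c(OCc4ccccc4)cc(OCc4ccccc4)c(-c4cc(C5CC(=O)c6c(OCc7ccccc7)cc(OCc7ccccc7)cc6O5)ccc4OCc4ccccc4)c3o2)cc1 | intermediate
12 | 5,7-bis(benzyloxy)-8-{2-(benzyloxy)-5-[5,7-bis(benzyloxy)-4-oxo-4H-chromen-2-yl]phenyl}-2-(4-methoxyphenyl)-4H-chromen-4-one (penta-O-benzylpodocarpusflavone A) | COc1ccc(-c2cc(=O)c3c(OCc4ccccc4)cc(OCc4ccccc4)c(-c4cc(-c5cc(=O)c6c(OCc7ccccc7)cc(OCc7ccccc7)cc6o5)ccc4OCc4ccccc4)c3o2)cc1 | intermediate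
13 | podocarpusflavone A, 8-[5-(5,7-dihydroxy-4-oxo-4H-chromen-2-yl)-2-hydroxyphenyl]-5,7-dihydroxy-2-(4-methoxyphenyl)-4H-chromen-4-one | COc1ccc(-c2cc(=O)c3c(O)cc(O)c(-c4cc(-c5cc(=O)c6c(O)cc(O)cc6o5)ccc4O)c3o2)cc1 | target

## Step count and risks

Total step count: 8.
Longest linear sequence: 7 steps (steps 1, 2, 3, 5, 6, 7, 8, from compound 1); step 4 is a one-step side branch.

**Steps most likely to fail**

**Step 5 (the proposed gold-catalysed C8–H arylation).** Ring A of 6 carries an acyl group and is a weaker nucleophile than 1,3,5-trimethoxybenzene. The biaryl formed is tri-ortho-substituted. Attack at C6 or C3 would give isomers.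

Fallback by known chemistry, setting out from 6 and 8 and coming back at 9: 6 is iodinated with I2/CF3CO2Ag in CH2Cl2 at 0 °C, the established C8-selective halogenation of 5,7-dialkoxyflavones, to give 5,7-bis(benzyloxy)-8-iodo-2-(4-methoxyphenyl)-4H-chromen-4-one F1. Iodide 8 is converted by Miyaura borylation (B2pin2, PdCl2(dppf), KOAc, dioxane, 90 °C) into 4-(benzyloxy)-3-(4,4,5,5-tetramethyl-1,3,2-dioxaborolan-2-yl)benzaldehyde F2. Suzuki–Miyaura coupling of F1 with F2 (Pd(PPh3)4, K2CO3, DMF/H2O, 90 °C) then gives 9.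

**Step 6 (Claisen–Schmidt condensation on the flavone-bearing aldehyde).** Prolonged KOH may open ring C of the acacetin unit. The hindered, poorly soluble aldehyde 9 may also condense slowly.

Fallback that avoids the aldol and the oxidative cyclisation, setting out from 9 (with 2 as partner) and coming back at 12: Pinnick oxidation of 9 (NaClO2, NaH2PO4, 2-methyl-2-butene, t-BuOH/THF/H2O) gives 4-(benzyloxy)-3-[5,7-bis(benzyloxy)-2-(4-methoxyphenyl)-4-oxo-4H-chromen-8-yl]benzoic acid F3. Esterification with the phenol of 2 (EDC·HCl, DMAP, CH2Cl2) gives 2-acetyl-3,5-bis(benzyloxy)phenyl 4-(benzyloxy)-3-[5,7-bis(benzyloxy)-2-(4-methoxyphenyl)-4-oxo-4H-chromen-8-yl]benzoate F4. Baker–Venkataraman acyl transfer (LiN(SiMe3)2, THF, −20 °C) gives 1-[2,4-bis(benzyloxy)-6-hydroxyphenyl]-3-{4-(benzyloxy)-3-[5,7-bis(benzyloxy)-2-(4-methoxyphenyl)-4-oxo-4H-chromen-8-yl]phenyl}propane-1,3-dione F5. Acid cyclodehydration (p-TsOH, toluene, 90 °C) closes ring C to give 12.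

**Step 8 (five-fold hydrogenolysis).** Traces of sulfur or iodine from step 7 can poison the catalyst. Partly debenzylated material may precipitate. Forcing the reaction risks reducing the C2=C3 bonds.

Fallback that replaces reduction by Lewis-acid dealkylation, setting out from 12 and coming back at 13: BCl3 (excess) with pentamethylbenzene as benzyl-cation scavenger in CH2Cl2 at −78 °C, then MeOH quench. This cleaves the benzyl ethers by ionisation, cannot touch the chromone double bonds and at this temperature spares the non-chelated 4'''-methyl ether. New compound on this path: none F0.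

## Further compounds

F1 | step 5 | 5,7-bis(benzyloxy)-8-iodo-2-(4-methoxyphenyl)-4H-chromen-4-one | COc1ccc(-c2cc(=O)c3c(OCc4ccccc4)cc(OCc4ccccc4)c(I)c3o2)cc1
F2 | step 5 | 4-(benzyloxy)-3-(4,4,5,5-tetramethyl-1,3,2-dioxaborolan-2-yl)benzaldehyde | O=Cc1ccc(OCc2ccccc2)c(B2OC(C)(C)C(C)(C)O2)c1
F3 | step 6 | 4-(benzyloxy)-3-[5,7-bis(benzyloxy)-2-(4-methoxyphenyl)-4-oxo-4H-chromen-8-yl]benzoic acid | COc1ccc(-c2cc(=O)c3c(OCc4ccccc4)cc(OCc4ccccc4)c(-c4cc(C(=O)O)ccc4OCc4ccccc4)c3o2)cc1
F4 | step 6 | 2-acetyl-3,5-bis(benzyloxy)phenyl 4-(benzyloxy)-3-[5,7-bis(benzyloxy)-2-(4-methoxyphenyl)-4-oxo-4H-chromen-8-yl]benzoate | COc1ccc(-c2cc(=O)c3c(OCc4ccccc4)cc(OCc4ccccc4)c(-c4cc(C(=O)Oc5cc(OCc6ccccc6)cc(OCc6ccccc6)c5C(C)=O)ccc4OCc4ccccc4)c3o2)cc1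
F5 | step 6 | 1-[2,4-bis(benzyloxy)-6-hydroxyphenyl]-3-{4-(benzyloxy)-3-[5,7-bis(benzyloxy)-2-(4-methoxyphenyl)-4-oxo-4H-chromen-8-yl]phenyl}propane-1,3-dione | COc1ccc(-c2cc(=O)c3c(OCc4ccccc4)cc(OCc4ccccc4)c(-c4cc(C(=O)CC(=O)c5c(O)cc(OCc6ccccc6)cc5OCc5ccccc5)ccc4OCc4ccccc4)c3o2)cc1
F0 | step 8 | none | none
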